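From the constants I wanted first the moment at which G stops gaining, so the scheme and the settings stand here.

    J → G (k1 = 3.1 × 10⁻⁴ s⁻¹)
    L + G → L + Q (k2 = 0.085 M⁻¹ s⁻¹)
    2 L ⇌ L2, settled at all times (K3 = 1900 M⁻¹)
    J + X → J.X (k4 = 0.017 M⁻¹ s⁻¹)

| flask | J | X | L | time | remark |
|---|---|---|---|---|---|
| alpha | 0.093 M | 0.0186 M | 5.3 mol% | 1.5 h | everything together in a closed stirred flask, run for 1.5 h |
| gamma | 0.093 M | 0.0186 M | 5.3 mol% |  | a single well-mixed tank run continuously and read at steady state, 1.5 h in it on average |
| eta | 0.093 M (fed, over 1.20 h) | 0.0186 M | 5.3 mol% | 1.5 h | a stirred flask in which J is dosed at a steady rate over 1.20 h without added volume, worked up at 1.5 h |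

- for a step with 2 of a species take k times the square, and two of it per event
- the stated concentrations are those of everything mixed, before any reaction; amounts are the same in each set-up
- the feed brings no volume worth counting
- run time (alpha): 1.5 h

* the set-up with the highest amount of G at the outlet or at the end, in percent of the J put in ("none" if the first two lie within 2 percentage points) (alpha / gamma / eta / none)
* amount of G at the outlet or at the end, in percent of the J put in, alpha
* amount of G at the outlet or at the end, in percent of the J put in, gamma
* amount of G at the outlet or at the end, in percent of the J put in, eta

1. I counted the catalyst in both its forms, [L] + 2K[L]² for the charge, which gave free [L] = 0.00101 M, so G, whose loss is pseudo-first-order at this steady [L], went at 8.63 × 10⁻⁵ s⁻¹.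

2. In the plain chain J → G → Q, with X away, [G] stops rising when k1[J] equals that loss times [G], and taking logarithms put this crest time, the logarithm of the ratio of the two constants over their difference, at 1.59 h.

3. For alpha I took two extremes: with X absent, the chain gave 61.0% of G at 1.5 h, and with X, the limiting reagent of the capture, taking its whole charge of J at the first instant, 48.8% remained.

4. J removed early costs more G than J removed late, because the run of 1.5 h is shorter than the crest time, so alpha had to lie between the extremes; and because the half-life of X by capture, 0.122 h with J held at its charge, is shorter than the run, I committed to the lower end and took gamma and eta no further.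

5. The forecast named alpha as best, with 49.6%, 36.5% and 41.3% for alpha, gamma and eta, its alpha standing slightly above mine, and it held that dosing in eta "leaves J unreacted".

The simulation gave alpha as best, with 49.7% for alpha, 36.5% for gamma and 41.7% for eta. In alpha at 1.50 h, G was being made 1.00 times as fast as it was used up, each step taken net, against a crest time of 1.59 h for the plain chain. The alpha flask read at 4.0 h, which is 2.52 crest times, held 30.3% of G and 49.2% of Q.

Its constants were set for the occasion; the result is computed.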